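**Retrosynthetic overview**

1. Numbering used here: the 14-membered carbocycle is C1–C14. C1 is the lactone O–C(CH3) carbon, C4 the CH that carries the acrylate carbon, C6 the CHOH, C7 the C(CH3)OH, C10=C11(CH3) the (Z)-alkene and C14 the CHOH; the 7-membered α-methylene lactone bridges C1 and C4.
2. Key disconnection C7–C8: the ring segment C7(OH)–C8H2–C9H2–C10H=C11(CH3) is a bishomoallylic tertiary carbinol, the retron of a reductive 1,3-diene/ketone coupling. The acyclic (Z)-diene methyl ketone 20 closes the carbocycle, and its C6 silyloxy stereocentre α to the ketone sets C7.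
3. The lactone is closed second, by 7-exo opening at C1 of a (1S,14S)-epoxide by the acrylic acid (inversion at C1, C14–OH released); the epoxide comes from Shi epoxidation of the (E)-C1=C14 alkene.
4. The chain is built around that alkene by two stereoselective Negishi couplings on a 1,1-dibromoalkene. Nerol gives C9–C14 with the (Z)-C10=C11 unit; (R)-carvone, cleaved at its enone C=C, gives C2–C7 with C4, C6, the methyl ketone and the acrylate carbons; CBr4 gives C1, Me2Zn its methyl, a Wittig reagent C8.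
5. Ring order: 14-membered carbocycle (step 16), then 7-membered lactone (step 19).

Key step: step 16

Remark: the ring alkene is taken exactly as drawn (C9 and C12 cis); (R)-carvone, nerol and the L-fructose-derived enantiomer of the Shi ketone are taken as commercial. TBS = tert-butyldimethylsilyl, TES = triethylsilyl, PMB = 4-methoxybenzyl.

**Route**

Step 1
Reactants: 1 (R)-carvone
Product: 2 (5R)-5-(3-hydroxyprop-1-en-2-yl)-2-methylcyclohex-2-en-1-one
Conditions: SeO2 (cat.), t-BuOOH, salicylic acid (cat.), CH2Cl2, 23 °C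
Reagents that add atoms: tert-butyl hydroperoxide, CC(C)(C)OO (oxygen relayed through selenium dioxide, O=[Se]=O)
Why: SeO2 allylic hydroxylation (ene reaction, then [2,3]-shift) should take the methyl group of the electron-rich 1,1-disubstituted alkene, while the enone C=C is deactivated and the stereocentre is untouched.

Step 2
Reactants: 2 (5R)-5-(3-hydroxyprop-1-en-2-yl)-2-methylcyclohex-2-en-1-one
Product: 3 (1R,5R)-5-(3-hydroxyprop-1-en-2-yl)-2-methylcyclohex-2-en-1-ol
Conditions: NaBH4, CeCl3·7H2O, MeOH, -78 °C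
Reagents that add atoms: none
Why: Luche 1,2-reduction; axial hydride delivery to the carvone enone should give the cis-1,5 allylic alcohol, which becomes C6 (R) of the target.

Step 3
Reactants: 3 (1R,5R)-5-(3-hydroxyprop-1-en-2-yl)-2-methylcyclohex-2-en-1-ol
Product: 4 (1R,5R)-1-(TBS-oxy)-5-[3-(TBS-oxy)prop-1-en-2-yl]-2-methylcyclohex-2-ene
Conditions: TBSCl (2.5 equiv), imidazole, DMF, 23 °C
Reagents that add atoms: tert-butyldimethylsilyl chloride, CC(C)(C)[Si](C)(C)Cl
Why: standard silyl ether formation on both hydroxyls; the bulky, non-chelating C6 silyl ether is wanted later for Felkin–Anh control.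

Step 4
Reactants: 4 (1R,5R)-1-(TBS-oxy)-5-[3-(TBS-oxy)prop-1-en-2-yl]-2-methylcyclohex-2-ene
Product: 6 (3S,5R)-5-(TBS-oxy)-3-[3-(TBS-oxy)prop-1-en-2-yl]-6-oxoheptanal, via ring epoxide 5 (not isolated)
Conditions: mCPBA, NaHCO3, CH2Cl2, -20 to 0 °C; then H5IO6, THF/H2O, 0 °C
Reagents that add atoms: 3-chloroperoxybenzoic acid, O=C(OO)c1cccc(Cl)c1; water, O
Why: Prilezhaev epoxidation of the most nucleophilic (trisubstituted) alkene, then periodic acid hydrolysis and glycol cleavage, should unzip the ring into the C7 methyl ketone and the C2 aldehyde without touching either stereocentre.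

Step 5
Reactants: 6 (3S,5R)-5-(TBS-oxy)-3-[3-(TBS-oxy)prop-1-en-2-yl]-6-oxoheptanal
Product: 7 (3R,5R)-3-(TBS-oxy)-5-[3-(TBS-oxy)prop-1-en-2-yl]-7-hydroxyheptan-2-one
Conditions: NaBH4, EtOH/CH2Cl2, -78 °C
Reagents that add atoms: none
Why: chemoselective borohydride reduction; at low temperature the aldehyde should react well before the hindered α-silyloxy ketone, and prompt reduction also forestalls intramolecular aldol reaction of the keto aldehyde.

Step 6
Reactants: 7 (3R,5R)-3-(TBS-oxy)-5-[3-(TBS-oxy)prop-1-en-2-yl]-7-hydroxyheptan-2-one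
Product: 8 (3R,5S)-3-(TBS-oxy)-5-[3-(TBS-oxy)prop-1-en-2-yl]-7-iodoheptan-2-one
Conditions: I2, PPh3, imidazole, CH2Cl2, 0 °C
Reagents that add atoms: iodine, II
Why: Appel-type iodination of the primary alcohol under neutral conditions that leave the ketone and silyl ethers alone (the descriptor at the branch carbon changes only through priorities).

Step 7
Reactants: 9 nerol
Product: 10 neryl 4-methoxybenzyl ether, 1-({[(2Z)-3,7-dimethylocta-2,6-dien-1-yl]oxy}methyl)-4-methoxybenzene
Conditions: NaH, PMBCl, Bu4NI (cat.), THF, 0 to 23 °C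
Reagents that add atoms: 4-methoxybenzyl chloride, COc1ccc(CCl)cc1
Why: Williamson etherification; the PMB ether tolerates organozinc and palladium chemistry (an allylic acetate would not) and deactivates the 2,3-alkene towards electrophilic oxidants.

Step 8
Reactants: 10 neryl 4-methoxybenzyl ether
Product: 12 (4Z)-6-[(4-methoxybenzyl)oxy]-4-methylhex-4-enal, via terminal epoxide 11 (not isolated)
Conditions: mCPBA, CH2Cl2, -20 °C; then H5IO6, THF/H2O, 0 °C
Reagents that add atoms: 3-chloroperoxybenzoic acid, O=C(OO)c1cccc(Cl)c1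
Why: Prilezhaev epoxidation should choose the distal trisubstituted alkene (the other is deactivated by the allylic oxygen), and periodic acid cleavage then excises acetone to leave the C14 aldehyde with the (Z)-alkene intact.

Step 9
Reactants: 12 (4Z)-6-[(4-methoxybenzyl)oxy]-4-methylhex-4-enal
Product: 13 1-({[(2Z)-7,7-dibromo-3-methylhepta-2,6-dien-1-yl]oxy}methyl)-4-methoxybenzene
Conditions: CBr4, PPh3, 2,6-lutidine, CH2Cl2, 0 °C
Reagents that add atoms: carbon tetrabromide, BrC(Br)(Br)Br
Why: Corey–Fuchs (Ramirez) dibromo-olefination of the aldehyde installs C1 as a 1,1-dibromoalkene, whose two C–Br bonds can be substituted one after the other.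

Step 10
Reactants: 8 (3R,5S)-3-(TBS-oxy)-5-[3-(TBS-oxy)prop-1-en-2-yl]-7-iodoheptan-2-one; 13 1-({[(2Z)-7,7-dibromo-3-methylhepta-2,6-dien-1-yl]oxy}methyl)-4-methoxybenzene
Product: 15 (3R,5R,8Z,12Z)-8-bromo-3-(TBS-oxy)-5-[3-(TBS-oxy)prop-1-en-2-yl]-14-[(4-methoxybenzyl)oxy]-12-methyltetradeca-8,12-dien-2-one, via alkylzinc iodide 14 (not isolated)
Conditions: Zn dust (activated with TMSCl), LiCl, THF, 40 °C; then 13, PdCl2(DPEphos) (cat.), THF/DMF, 23 °C
Reagents that add atoms: none
Why: zinc insertion gives a ketone-tolerant alkylzinc iodide, and Negishi coupling on the 1,1-dibromoalkene should be trans-selective because zerovalent palladium inserts into the less hindered C–Br bond trans to the alkyl chain, putting C2 trans to C13.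

Step 11
Reactants: 15 (3R,5R,8Z,12Z)-8-bromo-3-(TBS-oxy)-5-[3-(TBS-oxy)prop-1-en-2-yl]-14-[(4-methoxybenzyl)oxy]-12-methyltetradeca-8,12-dien-2-one
Product: 16 (3R,5R,8E,12Z)-3-(TBS-oxy)-5-[3-(TBS-oxy)prop-1-en-2-yl]-14-[(4-methoxybenzyl)oxy]-8,12-dimethyltetradeca-8,12-dien-2-one
Conditions: Me2Zn, Pd(P(t-Bu)3)2 (cat.), THF, 23 °C
Reagents that add atoms: dimethylzinc, C[Zn]C
Why: second Negishi coupling; with the bulky trialkylphosphine catalyst the remaining C–Br bond should be methylated with retention, giving the (E)-trisubstituted C1=C14 alkene, and uncatalysed Me2Zn does not add to the ketone.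

Step 12
Reactants: 16 (3R,5R,8E,12Z)-3-(TBS-oxy)-5-[3-(TBS-oxy)prop-1-en-2-yl]-14-[(4-methoxybenzyl)oxy]-8,12-dimethyltetradeca-8,12-dien-2-one
Product: 17 (3R,5R,8S,9S,12Z)-8,9-epoxy-3-(TBS-oxy)-5-[3-(TBS-oxy)prop-1-en-2-yl]-14-[(4-methoxybenzyl)oxy]-8,12-dimethyltetradec-12-en-2-one
Conditions: L-fructose-derived Shi ketone (0.3 equiv), Oxone (2KHSO5·KHSO4·K2SO4), K2CO3 buffer, Bu4NHSO4, MeCN/dimethoxymethane/H2O, 0 °C
Reagents that add atoms: potassium peroxymonosulfate, [K+].[O-]S(=O)(=O)OO
Why: Shi asymmetric epoxidation; the chiral dioxirane (spiro transition state, reagent control) should give the (S,S)-epoxide of the isolated (E)-trisubstituted alkene, while the two other alkenes each carry a deactivating allylic oxygen.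

Step 13
Reactants: 17 (3R,5R,8S,9S,12Z)-8,9-epoxy-3-(TBS-oxy)-5-[3-(TBS-oxy)prop-1-en-2-yl]-14-[(4-methoxybenzyl)oxy]-8,12-dimethyltetradec-12-en-2-one
Product: 18 (3R,5R,8S,9S,12Z)-8,9-epoxy-3-(TBS-oxy)-5-[3-(TBS-oxy)prop-1-en-2-yl]-14-hydroxy-8,12-dimethyltetradec-12-en-2-one
Conditions: DDQ, CH2Cl2/pH 7 buffer, 0 °C
Reagents that add atoms: none
Why: oxidative PMB ether cleavage under buffered, neutral conditions that spare the epoxide, the silyl ethers and the epimerisable α-silyloxy ketone.

Step 14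
Reactants: 18 (3R,5R,8S,9S,12Z)-8,9-epoxy-3-(TBS-oxy)-5-[3-(TBS-oxy)prop-1-en-2-yl]-14-hydroxy-8,12-dimethyltetradec-12-en-2-one
Product: 19 (3R,5R,8S,9S,12Z)-8,9-epoxy-3-(TBS-oxy)-5-[3-(TBS-oxy)prop-1-en-2-yl]-8,12-dimethyl-2-oxotetradec-12-en-14-al
Conditions: MnO2, CH2Cl2, 23 °C
Reagents that add atoms: none
Why: MnO2 oxidation is selective for the allylic alcohol and should give the neral-type (Z)-enal without acid or base that would isomerise it.

Step 15
Reactants: 19 (3R,5R,8S,9S,12Z)-8,9-epoxy-3-(TBS-oxy)-5-[3-(TBS-oxy)prop-1-en-2-yl]-8,12-dimethyl-2-oxotetradec-12-en-14-al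
Product: 20 (3R,5R,8S,9S,12Z)-8,9-epoxy-3-(TBS-oxy)-5-[3-(TBS-oxy)prop-1-en-2-yl]-8,12-dimethylpentadeca-12,14-dien-2-one
Conditions: Ph3PCH3Br (1.05 equiv), KN(SiMe3)2, THF, -78 to -20 °C
Reagents that add atoms: methyltriphenylphosphonium bromide, C[P+](c1ccccc1)(c1ccccc1)c1ccccc1.[Br-]
Why: Wittig methylenation; one equivalent of the ylide at low temperature should take the enal long before the hindered methyl ketone, adding C8 and giving the (Z)-1,3-diene with the trisubstituted alkene geometry unchanged.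

Step 16
Reactants: 20 (3R,5R,8S,9S,12Z)-8,9-epoxy-3-(TBS-oxy)-5-[3-(TBS-oxy)prop-1-en-2-yl]-8,12-dimethylpentadeca-12,14-dien-2-one
Product: 21 (1S,4R,6R,7S,10Z,14S)-1,14-epoxy-6-(TBS-oxy)-4-[3-(TBS-oxy)prop-1-en-2-yl]-1,7,11-trimethylcyclotetradec-10-en-7-ol (target numbering)
Conditions: Ni(acac)2 (0.3 equiv), Et2Zn (3 equiv), THF, 23 °C, syringe-pump addition of 20 (final concentration about 1 mM); aqueous work-up
Reagents that add atoms: none
Why: Proposed new method: zerovalent nickel, generated from Ni(acac)2 and Et2Zn, binds the unsubstituted vinyl terminus of the (Z)-diene and couples it oxidatively with the zinc-activated C7 ketone to an oxanickelacycle with an η3-allyl unit over C9–C11 (C7–C8 formed); ethyl transfer from zinc to nickel, β-hydride elimination and C–H reductive elimination at C9 then release the zinc alkoxide of 21 and ethene. The closest known reaction is the intermolecular nickel-catalysed homoallylation of aldehydes and ketones with 1,3-dienes promoted by Et2Zn or Et3B (Tamaru type); nickel-catalysed reductive macrocyclisation is known for ynals, so the ring-closing diene–ketone version is the new element. The 14-membered carbocycle closes exo at the carbonyl (oxygen outside the ring) and endo at the diene (both carbons of the reacting vinyl group inside the ring). The only new stereocentre, C7, is set by polar Felkin–Anh control: the non-chelating C6 silyloxy group stands anti to the forming bond, which gives the 6,7-anti (7S) carbinol. The step needs attack through the CH2 terminus with hydrogen delivery to C9, secured because the other diene terminus is fully substituted; it needs retention of the C10=C11 (Z) geometry, secured because the allyl unit cannot rotate about C10–C11 without a nickel–carbon σ-bond at tertiary C11; and it needs ring closure over oligomerisation, secured by slow addition at high dilution, while the isolated 1,1-disubstituted alkene, the trisubstituted epoxide and the silyl ethers are not substrates for this catalyst.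

Step 17
Reactants: 21 (1S,4R,6R,7S,10Z,14S)-1,14-epoxy-6-(TBS-oxy)-4-[3-(TBS-oxy)prop-1-en-2-yl]-1,7,11-trimethylcyclotetradec-10-en-7-ol
Product: 22 (1S,4R,6R,7S,10Z,14S)-1,14-epoxy-6-(TBS-oxy)-4-(3-hydroxyprop-1-en-2-yl)-1,7,11-trimethylcyclotetradec-10-en-7-ol
Conditions: NH4F, MeOH, 23 to 40 °C
Reagents that add atoms: none
Why: fluoride-mediated desilylation under neutral conditions should remove the unhindered primary allylic silyl ether well before the secondary one flanked by the quaternary carbinol, and leaves the epoxide closed.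

Step 18
Reactants: 22 (1S,4R,6R,7S,10Z,14S)-1,14-epoxy-6-(TBS-oxy)-4-(3-hydroxyprop-1-en-2-yl)-1,7,11-trimethylcyclotetradec-10-en-7-ol
Product: 23 2-[(1S,4R,6R,7S,10Z,14S)-1,14-epoxy-6-(TBS-oxy)-7-hydroxy-1,7,11-trimethylcyclotetradec-10-en-4-yl]prop-2-enal
Conditions: MnO2, CH2Cl2, 23 °C
Reagents that add atoms: none
Why: MnO2 oxidation touches only the allylic primary alcohol; the tertiary C7 hydroxyl cannot be oxidised.

Step 19
Reactants: 23 2-[(1S,4R,6R,7S,10Z,14S)-1,14-epoxy-6-(TBS-oxy)-7-hydroxy-1,7,11-trimethylcyclotetradec-10-en-4-yl]prop-2-enal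
Product: 25 C6 TBS ether of the target (1R,4R,6R,7S,10Z,14S; ε-lactone closed and C14–OH free), via epoxy acid 24 (not isolated)
Conditions: NaClO2, NaH2PO4, 2-methyl-2-butene, t-BuOH/H2O, 0 °C; then camphorsulfonic acid (cat.), CH2Cl2, 0 to 23 °C
Reagents that add atoms: sodium chlorite, [Na+].[O-]Cl=O
Why: Pinnick oxidation gives the acrylic acid, and Brønsted-acid-promoted epoxide opening should then proceed 7-exo at the tertiary carbon C1 with inversion, giving C1 (R) with the lactone oxygen and C14 (S) with the retained hydroxyl; only the epoxide carbon is electrophilic, so the C7 hydroxyl cannot compete for the acyl group.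

Step 20
Reactants: 25 C6 TBS ether of the target
Product: 26 CNP0263298.1
Conditions: HF·pyridine, pyridine, THF, 0 to 23 °C
Reagents that add atoms: none
Why: acidic fluoride desilylation frees the C6 hydroxyl without the basic conditions that would invite Michael addition to the α-methylene lactone or acyl migration to the six-membered lactone on O6.

**Compound list**

1 | (R)-carvone | CC1=CC[C@@H](C(C)=C)CC1=O | starting material
2 | (5R)-5-(3-hydroxyprop-1-en-2-yl)-2-methylcyclohex-2-en-1-one | CC1=CC[C@@H](C(=C)CO)CC1=O | intermediate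
3 | (1R,5R)-5-(3-hydroxyprop-1-en-2-yl)-2-methylcyclohex-2-en-1-ol | CC1=CC[C@@H](C(=C)CO)C[C@H]1O | intermediate
4 | bis-TBS ether of 3 | CC1=CC[C@@H](C(=C)CO[Si](C)(C)C(C)(C)C)C[C@H]1O[Si](C)(C)C(C)(C)C | intermediate
5 | 2,3-epoxide of 4 (both epoxide faces; these two centres are lost in the cleavage) | CC12OC1C[C@@H](C(=C)CO[Si](C)(C)C(C)(C)C)C[C@H]2O[Si](C)(C)C(C)(C)C | intermediate
6 | (3S,5R)-5-(TBS-oxy)-3-[3-(TBS-oxy)prop-1-en-2-yl]-6-oxoheptanal | O=CC[C@@H](C(=C)CO[Si](C)(C)C(C)(C)C)C[C@@H](O[Si](C)(C)C(C)(C)C)C(C)=O | intermediate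
7 | (3R,5R)-3-(TBS-oxy)-5-[3-(TBS-oxy)prop-1-en-2-yl]-7-hydroxyheptan-2-one | OCC[C@@H](C(=C)CO[Si](C)(C)C(C)(C)C)C[C@@H](O[Si](C)(C)C(C)(C)C)C(C)=O | intermediate
8 | (3R,5S)-3-(TBS-oxy)-5-[3-(TBS-oxy)prop-1-en-2-yl]-7-iodoheptan-2-one | ICC[C@@H](C(=C)CO[Si](C)(C)C(C)(C)C)C[C@@H](O[Si](C)(C)C(C)(C)C)C(C)=O | intermediate
9 | nerol, (2Z)-3,7-dimethylocta-2,6-dien-1-ol | CC(C)=CCC/C(C)=C\CO | starting material
10 | neryl 4-methoxybenzyl ether | COc1ccc(COC/C=C(/C)CCC=C(C)C)cc1 | intermediate
11 | 6,7-epoxide of 10 (racemic) | COc1ccc(COC/C=C(/C)CCC2OC2(C)C)cc1 | intermediate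
12 | (4Z)-6-[(4-methoxybenzyl)oxy]-4-methylhex-4-enal | COc1ccc(COC/C=C(/C)CCC=O)cc1 | intermediate
13 | 1-({[(2Z)-7,7-dibromo-3-methylhepta-2,6-dien-1-yl]oxy}methyl)-4-methoxybenzene | COc1ccc(COC/C=C(/C)CCC=C(Br)Br)cc1 | intermediate
14 | alkylzinc iodide from 8 | I[Zn]CC[C@@H](C(=C)CO[Si](C)(C)C(C)(C)C)C[C@@H](O[Si](C)(C)C(C)(C)C)C(C)=O | intermediate
15 | (3R,5R,8Z,12Z)-8-bromo-3-(TBS-oxy)-5-[3-(TBS-oxy)prop-1-en-2-yl]-14-[(4-methoxybenzyl)oxy]-12-methyltetradeca-8,12-dien-2-one | COc1ccc(COC/C=C(/C)CC/C=C(\Br)CC[C@@H](C(=C)CO[Si](C)(C)C(C)(C)C)C[C@@H](O[Si](C)(C)C(C)(C)C)C(C)=O)cc1 | intermediate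
16 | (3R,5R,8E,12Z)-3-(TBS-oxy)-5-[3-(TBS-oxy)prop-1-en-2-yl]-14-[(4-methoxybenzyl)oxy]-8,12-dimethyltetradeca-8,12-dien-2-one | COc1ccc(COC/C=C(/C)CC/C=C(\C)CC[C@@H](C(=C)CO[Si](C)(C)C(C)(C)C)C[C@@H](O[Si](C)(C)C(C)(C)C)C(C)=O)cc1 | intermediate
17 | (8S,9S)-epoxide of 16 | COc1ccc(COC/C=C(/C)CC[C@@H]2O[C@@]2(C)CC[C@@H](C(=C)CO[Si](C)(C)C(C)(C)C)C[C@@H](O[Si](C)(C)C(C)(C)C)C(C)=O)cc1 | intermediate
18 | (Z)-allylic alcohol, 14-hydroxy analogue of 17 | OC/C=C(/C)CC[C@@H]1O[C@@]1(C)CC[C@@H](C(=C)CO[Si](C)(C)C(C)(C)C)C[C@@H](O[Si](C)(C)C(C)(C)C)C(C)=O | intermediate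
19 | (Z)-enal from 18 | O=C/C=C(/C)CC[C@@H]1O[C@@]1(C)CC[C@@H](C(=C)CO[Si](C)(C)C(C)(C)C)C[C@@H](O[Si](C)(C)C(C)(C)C)C(C)=O | intermediate
20 | (3R,5R,8S,9S,12Z)-8,9-epoxy-3-(TBS-oxy)-5-[3-(TBS-oxy)prop-1-en-2-yl]-8,12-dimethylpentadeca-12,14-dien-2-one | C=C/C=C(/C)CC[C@@H]1O[C@@]1(C)CC[C@@H](C(=C)CO[Si](C)(C)C(C)(C)C)C[C@@H](O[Si](C)(C)C(C)(C)C)C(C)=O | intermediate
21 | epoxy macrocycle, (1S,4R,6R,7S,10Z,14S)-1,14-epoxy-6-(TBS-oxy)-4-[3-(TBS-oxy)prop-1-en-2-yl]-1,7,11-trimethylcyclotetradec-10-en-7-ol | C=C(CO[Si](C)(C)C(C)(C)C)[C@H]1C[C@@H](O[Si](C)(C)C(C)(C)C)[C@@](C)(O)CC/C=C(/C)CC[C@@H]2O[C@@]2(C)CC1 | intermediate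
22 | primary allylic alcohol from 21 | C=C(CO)[C@H]1C[C@@H](O[Si](C)(C)C(C)(C)C)[C@@](C)(O)CC/C=C(/C)CC[C@@H]2O[C@@]2(C)CC1 | intermediate
23 | 2-substituted acrolein from 22 | C=C(C=O)[C@H]1C[C@@H](O[Si](C)(C)C(C)(C)C)[C@@](C)(O)CC/C=C(/C)CC[C@@H]2O[C@@]2(C)CC1 | intermediate
24 | epoxy acrylic acid from 23 | C=C(C(=O)O)[C@H]1C[C@@H](O[Si](C)(C)C(C)(C)C)[C@@](C)(O)CC/C=C(/C)CC[C@@H]2O[C@@]2(C)CC1 | intermediate
25 | C6 TBS ether of the target | C=C1C(=O)O[C@]2(C)CC[C@@H]1C[C@@H](O[Si](C)(C)C(C)(C)C)[C@@](C)(O)CC/C=C(/C)CC[C@@H]2O | intermediate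
26 | CNP0263298.1, (1R,4R,6R,7S,10Z,14S) in the numbering above | C=C1C(=O)O[C@]2(C)CC[C@@H]1C[C@@H](O)[C@@](C)(O)CC/C=C(/C)CC[C@@H]2O | target

**Step count and risks**

Total steps: 20. Longest linear sequence: 17 steps (steps 1–6 and 10–20, from (R)-carvone).

Steps most likely to fail:

Step 16 (proposed new method). The ring closure may lose to oligomerisation, to diene dimerisation or to simple ethyl transfer to the ketone, and the facial selectivity at C7 may be overridden by the conformation of the forming ring. The fallback closes the same bond by a samarium Barbier reaction. It sets out from 20: the ketone would be reduced with NaBH4 to the secondary alcohol F1 (both epimers), so that it cannot consume the borane. The vinyl terminus of the diene would be hydroborated with disiamylborane and oxidised with NaBO3·4H2O to the primary alcohol F2, the primary hydroxyl exchanged for iodide (I2, PPh3, imidazole) to give the iodo alcohol F3, and the secondary alcohol reoxidised with Dess–Martin periodinane to the iodo ketone F4. SmI2 in THF/HMPA under high dilution would then add the primary alkylsamarium to the ketone and come back to the route at 21.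

Step 19. The protonated epoxide may be captured across the ring by the C10=C11 alkene, or rearrange by hydride shift, faster than the seven-membered lactone closes. The fallback makes the C1–O bond by acylation instead of epoxide opening. It sets out from 23: dilute aqueous HClO4 in THF would hydrolyse the epoxide with a large excess of water (attack at C1 with inversion) to the triol enal F5. The only secondary hydroxyl, at C14, would be silylated (TESCl, imidazole) to give the TES ether F6, and Pinnick oxidation would give the hydroxy acid F7. Shiina macrolactonisation (2-methyl-6-nitrobenzoic anhydride, DMAP, high dilution) onto the C1 hydroxyl would give the bis-silyl lactone F8; the C7 hydroxyl is the more shielded of the two tertiary alcohols, next to the C6 silyl ether, but this regioselectivity is the weak point of the fallback. HF·pyridine would remove both silyl groups and come back to the route at 26.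

Step 10 (with step 11). Alkene geometry may erode in the two palladium-catalysed substitutions, through incomplete trans-selectivity in the first or stereoinversion in the methylation. The fallback fixes the geometry by alkyne hydrometalation. It sets out from 13: n-BuLi followed by MeI would give the methyl alkyne F9. Hydrozirconation with Cp2Zr(H)Cl (excess, 50 °C, to equilibrate zirconium onto the methyl-bearing carbon) and iodination would give the (E)-vinyl iodide F10. A single Negishi coupling of F10 with the alkylzinc iodide 14 (made from 8 as in step 10) under Pd(PPh3)4 would come back to the route at 16.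

Further compounds
F1 | step 16 | secondary alcohol from reduction of the ketone of 20 (both epimers) | C=C/C=C(/C)CC[C@@H]1O[C@@]1(C)CC[C@@H](C(=C)CO[Si](C)(C)C(C)(C)C)C[C@@H](O[Si](C)(C)C(C)(C)C)C(C)O
F2 | step 16 | primary alcohol from hydroboration of the diene terminus of F1 | OCC/C=C(/C)CC[C@@H]1O[C@@]1(C)CC[C@@H](C(=C)CO[Si](C)(C)C(C)(C)C)C[C@@H](O[Si](C)(C)C(C)(C)C)C(C)O
F3 | step 16 | iodo alcohol | ICC/C=C(/C)CC[C@@H]1O[C@@]1(C)CC[C@@H](C(=C)CO[Si](C)(C)C(C)(C)C)C[C@@H](O[Si](C)(C)C(C)(C)C)C(C)O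
F4 | step 16 | iodo ketone | ICC/C=C(/C)CC[C@@H]1O[C@@]1(C)CC[C@@H](C(=C)CO[Si](C)(C)C(C)(C)C)C[C@@H](O[Si](C)(C)C(C)(C)C)C(C)=O
F5 | step 19 | triol enal (C1, C7 and C14 hydroxyls free, C6 TBS ether) | C=C(C=O)[C@H]1C[C@@H](O[Si](C)(C)C(C)(C)C)[C@@](C)(O)CC/C=C(/C)CC[C@H](O)[C@](C)(O)CC1
F6 | step 19 | C14 TES ether of F5 | C=C(C=O)[C@H]1C[C@@H](O[Si](C)(C)C(C)(C)C)[C@@](C)(O)CC/C=C(/C)CC[C@H](O[Si](CC)(CC)CC)[C@](C)(O)CC1
F7 | step 19 | hydroxy acid from F6 | C=C(C(=O)O)[C@H]1C[C@@H](O[Si](C)(C)C(C)(C)C)[C@@](C)(O)CC/C=C(/C)CC[C@H](O[Si](CC)(CC)CC)[C@](C)(O)CC1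
F8 | step 19 | bis-silyl lactone (C6 TBS, C14 TES) | C=C1C(=O)O[C@]2(C)CC[C@@H]1C[C@@H](O[Si](C)(C)C(C)(C)C)[C@@](C)(O)CC/C=C(/C)CC[C@@H]2O[Si](CC)(CC)CC
F9 | step 10 | methyl alkyne, 1-methoxy-4-({[(2Z)-3-methyloct-2-en-6-yn-1-yl]oxy}methyl)benzene | COc1ccc(COC/C=C(/C)CCC#CC)cc1
F10 | step 10 | (E)-vinyl iodide, 1-({[(2Z,6E)-7-iodo-3-methylocta-2,6-dien-1-yl]oxy}methyl)-4-methoxybenzene | COc1ccc(COC/C=C(/C)CC/C=C(\C)I)cc1
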